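**Retrosynthetic overview** (chamigrane locants: ring A = C1–C6, spiro carbon C6, ring B = C6–C11)
1. Target ⇐ acetylation and desilylation ⇐ hydroxyl-directed bromochlorination of a C2=C3 alkene in ring A (C5–OH delivers Cl to C3).
2. C2=C3 / C5–OH ⇐ deconjugative reduction of the C3=C4–C5=O enone ⇐ dehydrogenation of a C5 ketone that can enolise only toward C4.
3. Ring B ⇐ Diels–Alder disconnection of C10–C11 and C6–C7: (S)-pulegone (ring A, C11 and its two methyls) plus a (2Z,4E)-5-bromo-2-silyloxypenta-2,4-diene (C7–C10 and the C7 methyl); C8=C9 is then saturated.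
4. Enabling feature: the C5 oxygen is α to the spiro carbon C6, so at the ketone level C6=C11 is an exocyclic enone; ring B carries O on C7 and Br on C10 at the two ends of the C8–C9 edge, which is the retron of a cycloadduct of a terminally oxygenated bromodiene.
5. Ring order: ring A from the chiral pool, ring B by the key step; the C3 methyl stereocentre of pulegone relays chirality to C6 and is then erased.

Key step: step 4

Assumption: (S)-(−)-pulegone and pent-4-yn-2-ol are taken as commercial, and all spirocycles are named with the chamigrane locants given above.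

**Step 1**
Reactants: 1 pent-4-yn-2-ol (racemic)
Product: 3 (E)-5-bromopent-4-en-2-ol, via alkenylzirconocene 2 (not isolated)
Conditions: Cp2Zr(H)Cl (2.2 equiv), THF, 0 °C to rt; then NBS, 0 °C; aqueous work-up
Reagents that add atoms: N-bromosuccinimide (NBS), O=C1CCC(=O)N1Br
Why: Hydrozirconation–bromination: after the hydroxyl has consumed one equivalent of hydride as its Cp2Zr(Cl) alkoxide, syn addition of Zr–H places zirconium on the terminal carbon and bromination cleaves the C–Zr bond with retention, which should give only the E bromoalkene.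

**Step 2**
Reactants: 3 (E)-5-bromopent-4-en-2-ol
Product: 4 (E)-5-bromopent-4-en-2-one
Conditions: Dess–Martin periodinane, CH2Cl2, 0 °C
Reagents that add atoms: none
Why: Dess–Martin oxidation under neutral conditions should convert the secondary alcohol into the ketone without moving the β,γ double bond into conjugation.

**Step 3**
Reactants: 4 (E)-5-bromopent-4-en-2-one
Product: 5 (2Z,4E)-5-bromo-2-(triethylsilyloxy)penta-2,4-diene
Conditions: TESOTf, Et3N, Et2O, −78 to 0 °C
Reagents that add atoms: triethylsilyl trifluoromethanesulfonate (TESOTf), CC[Si](CC)(CC)OS(=O)(=O)C(F)(F)F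
Why: Soft enolisation (silyl triflate and amine) removes a proton from the doubly activated C3 methylene rather than from the methyl group and should give the thermodynamically preferred Z enol ether (silyloxy cis to the bromovinyl chain) with the E bromoalkene intact.

**Step 4**
Reactants: 5 (2Z,4E)-5-bromo-2-(triethylsilyloxy)penta-2,4-diene; 6 (S)-(−)-pulegone
Product: 7 (3S,6S,7R,10R)-10-bromo-3,7,11,11-tetramethyl-7-(triethylsilyloxy)spiro[5.5]undec-8-en-5-one
Conditions: Et3SiNTf2 (10 mol %, prepared separately), CH2Cl2, −78 to −30 °C, slow addition of 5 to 6; then Et3N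
Reagents that add atoms: none
Why: This is a Lewis-acid-promoted Diels–Alder reaction of the kind used for hindered enone/silyloxydiene pairs that create adjacent quaternary carbons: the separately prepared silyl triflimide Et3SiNTf2 binds the C5 carbonyl of the s-cis-locked exocyclic enone, so that no dienol ether is spent on making the catalyst, and the addition is strongly asynchronous, the unhindered terminus C10 of the dienol ether bonding first to the β-carbon C11 and the enolate carbon C6 then closing on the oxocarbenium carbon C7 before bond rotation. Ring B is closed as a six-membered ring by a suprafacial [4+2] addition across C6=C11 (the second bond is a six-membered enolate-to-oxocarbenium closure), which makes ring A spiro at C6 and carries every atom of 5 and 6 into 7. The regiochemistry (C10 to C11, C7 to C6) follows from the 1-silyloxy donor, which makes C10 the nucleophilic end of the diene while C11 is the electrophilic end of the enone. C10 and C7 are fixed relative to each other by the diene geometry (4E bromine outside, 2Z silyloxy inside) and relative to C6 by the exo transition state preferred by α-branched s-cis enones (ring CH2 C1 under the diene, C5=O away), which puts Br and the C7 methyl cis to C1 and the silyloxy group cis to C5. The absolute configuration at C6 comes from (S)-pulegone: the diene should add to the equatorial face of the exocyclic alkene, anti to the axial hydrogens at C2 and C4 of the chair whose C3 methyl is equatorial, so that C11 ends up cis to that methyl. The step needs γ- over α-reactivity of the dienol ether, exo over endo addition and equatorial over axial attack; these are secured by the unhindered CH terminus at C10, by the α-alkyl branch of the enone and by the methyl-anchored chair, and the two facial adducts are diastereomers that should be separable.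

**Step 5**
Reactants: 7 (3S,6S,7R,10R)-10-bromo-3,7,11,11-tetramethyl-7-(triethylsilyloxy)spiro[5.5]undec-8-en-5-one
Product: 8 (3S,6S,7R,10R)-10-bromo-3,7,11,11-tetramethyl-7-(triethylsilyloxy)spiro[5.5]undecan-5-one
Conditions: 2-nitrobenzenesulfonyl hydrazide, Et3N, CH2Cl2, rt
Reagents that add atoms: none
Why: Diimide reduction transfers H2 in a concerted syn fashion to the cis-disubstituted C8=C9 bond and should leave the allylic C10–Br bond, which a metal hydrogenation catalyst would cleave, untouched; no stereocentre is created.

**Step 6**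
Reactants: 8 (3S,6S,7R,10R)-10-bromo-3,7,11,11-tetramethyl-7-(triethylsilyloxy)spiro[5.5]undecan-5-one
Product: 9 (6S,7R,10R)-10-bromo-3,7,11,11-tetramethyl-7-(triethylsilyloxy)spiro[5.5]undec-3-en-5-one
Conditions: IBX, 4-methoxypyridine N-oxide, DMSO, rt
Reagents that add atoms: none
Why: IBX dehydrogenation of a ketone to its enone: the C5 ketone can enolise only toward C4 because C6 is quaternary, so the new double bond must be C3=C4, and the C3 stereocentre, whose task ended in step 4, is erased.

**Step 7**
Reactants: 9 (6S,7R,10R)-10-bromo-3,7,11,11-tetramethyl-7-(triethylsilyloxy)spiro[5.5]undec-3-en-5-one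
Product: 12 (5R,6R,7R,10R)-10-bromo-3,7,11,11-tetramethyl-7-(triethylsilyloxy)spiro[5.5]undec-2-en-5-ol, via potassium dienolate 10 (not isolated), via deconjugated ketone 11 (not isolated)
Conditions: KOtBu, tBuOH/THF, 0 °C; AcOH/H2O, −40 °C; then NaBH4, EtOH, −40 to 0 °C
Reagents that add atoms: none
Why: Deconjugation by kinetic α-protonation of an extended dienolate followed by borohydride reduction (the classical conversion of a conjugated enone into a homoallylic alcohol): thermodynamic γ-deprotonation at C2 gives the linear dienolate, protonation at C4 moves the double bond to C2=C3, and hydride should add to C5 anti to the pseudo-axial C6–C7 bond (the silyloxy-bearing carbon held perpendicular to the carbonyl), giving the equatorial 5R alcohol cis to C7.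

**Step 8**
Reactants: 12 (5R,6R,7R,10R)-10-bromo-3,7,11,11-tetramethyl-7-(triethylsilyloxy)spiro[5.5]undec-2-en-5-ol
Product: 13 (2S,3S,5R,6R,7R,10R)-2,10-dibromo-3-chloro-3,7,11,11-tetramethyl-7-(triethylsilyloxy)spiro[5.5]undecan-5-ol
Conditions: NBS, ClTi(OiPr)3 (1.1 equiv), CH2Cl2/hexanes, −20 °C
Reagents that add atoms: N-bromosuccinimide (NBS), O=C1CCC(=O)N1Br; chlorotitanium triisopropoxide ClTi(OiPr)3, CC(C)O[Ti](Cl)(OC(C)C)OC(C)C
Why: Proposed new method: NBS forms the bromonium ion on C2=C3 while the ClTi(OiPr)2 unit bound to O5 holds its chloride over the ring face of O5, and the chloride should pass to the tertiary, Markovnikov carbon C3 through a six-membered Cl–Ti–O5–C5–C4–C3 array, so that Cl ends cis to the C5 oxygen and Br at C2 anti to Cl, the silyl ether keeping O7 from opening the bromonium ion; the closest known reaction type is the ClTi(OiPr)3-mediated, alkoxide-directed bromochlorination of allylic alcohols, in which chloride is delivered through an array of the same size, extended here to a cyclic homoallylic alcohol.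

**Step 9**
Reactants: 13 (2S,3S,5R,6R,7R,10R)-2,10-dibromo-3-chloro-3,7,11,11-tetramethyl-7-(triethylsilyloxy)spiro[5.5]undecan-5-ol
Product: 14 (2S,3S,5R,6R,7R,10R)-2,10-dibromo-3-chloro-3,7,11,11-tetramethylspiro[5.5]undecane-5,7-diol
Conditions: HF·pyridine, pyridine, THF, 0 °C
Reagents that add atoms: none
Why: Fluoride-mediated desilylation should cleave the tertiary triethylsilyl ether under buffered conditions that leave the tertiary chloride and both bromides untouched; no stereocentre is affected.

**Step 10**
Reactants: 14 (2S,3S,5R,6R,7R,10R)-2,10-dibromo-3-chloro-3,7,11,11-tetramethylspiro[5.5]undecane-5,7-diol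
Product: 15 (2S,3S,5R,6R,7R,10R)-2,10-dibromo-3-chloro-7-hydroxy-3,7,11,11-tetramethylspiro[5.5]undecan-5-yl acetate
Conditions: Ac2O, pyridine, DMAP (cat.), CH2Cl2, 0 °C to rt
Reagents that add atoms: acetic anhydride, CC(=O)OC(C)=O
Why: DMAP-catalysed acylation should acetylate only the secondary C5 hydroxyl, the tertiary C7 hydroxyl next to the quaternary spiro carbon being inert under these conditions; no stereocentre is affected.

**Compound list**
1 | pent-4-yn-2-ol (racemic) | CC(O)CC#C | starting material
2 | O-zirconated (E)-alkenylzirconocene chloride from 1 | CC(O[Zr](Cl)(C1C=CC=C1)C1C=CC=C1)C/C=C/[Zr](Cl)(C1C=CC=C1)C1C=CC=C1 | intermediate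
3 | (E)-5-bromopent-4-en-2-ol (racemic) | CC(O)C/C=C/Br | intermediate
4 | (E)-5-bromopent-4-en-2-one | CC(=O)C/C=C/Br | intermediate
5 | (2Z,4E)-5-bromo-2-(triethylsilyloxy)penta-2,4-diene | C/C(O[Si](CC)(CC)CC)=C/C=C/Br | intermediate
6 | (S)-(−)-pulegone, (5S)-5-methyl-2-(propan-2-ylidene)cyclohexan-1-one | C[C@H]1CCC(=C(C)C)C(=O)C1 | starting material
7 | (3S,6S,7R,10R)-10-bromo-3,7,11,11-tetramethyl-7-(triethylsilyloxy)spiro[5.5]undec-8-en-5-one | O=C1C[C@@H](C)CC[C@@]12C(C)(C)[C@H](Br)C=C[C@@]2(C)O[Si](CC)(CC)CC | intermediate
8 | (3S,6S,7R,10R)-10-bromo-3,7,11,11-tetramethyl-7-(triethylsilyloxy)spiro[5.5]undecan-5-one | O=C1C[C@@H](C)CC[C@@]12C(C)(C)[C@H](Br)CC[C@@]2(C)O[Si](CC)(CC)CC | intermediate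
9 | (6S,7R,10R)-10-bromo-3,7,11,11-tetramethyl-7-(triethylsilyloxy)spiro[5.5]undec-3-en-5-one | O=C1C=C(C)CC[C@@]12C(C)(C)[C@H](Br)CC[C@@]2(C)O[Si](CC)(CC)CC | intermediate
10 | potassium 2,4-dien-5-olate of 9 (C6, C7, C10 as in 9) | [K+].[O-]C1=CC(C)=CC[C@@]12C(C)(C)[C@H](Br)CC[C@@]2(C)O[Si](CC)(CC)CC | intermediate
11 | (6S,7R,10R)-10-bromo-3,7,11,11-tetramethyl-7-(triethylsilyloxy)spiro[5.5]undec-2-en-5-one | O=C1CC(C)=CC[C@@]12C(C)(C)[C@H](Br)CC[C@@]2(C)O[Si](CC)(CC)CC | intermediate
12 | (5R,6R,7R,10R)-10-bromo-3,7,11,11-tetramethyl-7-(triethylsilyloxy)spiro[5.5]undec-2-en-5-ol | O[C@@H]1CC(C)=CC[C@@]12C(C)(C)[C@H](Br)CC[C@@]2(C)O[Si](CC)(CC)CC | intermediate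
13 | (2S,3S,5R,6R,7R,10R)-2,10-dibromo-3-chloro-3,7,11,11-tetramethyl-7-(triethylsilyloxy)spiro[5.5]undecan-5-ol | O[C@@H]1C[C@](C)(Cl)[C@@H](Br)C[C@@]12C(C)(C)[C@H](Br)CC[C@@]2(C)O[Si](CC)(CC)CC | intermediate
14 | (2S,3S,5R,6R,7R,10R)-2,10-dibromo-3-chloro-3,7,11,11-tetramethylspiro[5.5]undecane-5,7-diol | O[C@@H]1C[C@](C)(Cl)[C@@H](Br)C[C@@]12C(C)(C)[C@H](Br)CC[C@@]2(C)O | intermediate
15 | (2S,3S,5R,6R,7R,10R)-2,10-dibromo-3-chloro-7-hydroxy-3,7,11,11-tetramethylspiro[5.5]undecan-5-yl acetate | CC(=O)O[C@@H]1C[C@](C)(Cl)[C@@H](Br)C[C@@]12C(C)(C)[C@H](Br)CC[C@@]2(C)O | target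

**Step count**
Total: 10 steps. Longest linear sequence: 10 steps (1 → 3 → 4 → 5 → 7 → 8 → 9 → 12 → 13 → 14 → 15); the pulegone branch enters at step 4.

**Steps most likely to fail**

1. Step 8 (bromochlorination, the proposed new method). What may go wrong:
- bromonium formation on the face syn to C11 may be slow, so that undirected chloride attack from the other face gives the 2,3-diastereomer;
- chloride may be delivered to C2;
- the C5 alkoxide may be brominated or oxidised instead of directing.

Fallback (known substrate-controlled addition on the acetate instead of alkoxide-directed delivery; sets out from 12, returns at 15): acetylation (Ac2O, DMAP, pyridine) should give the (5R,6R,7R,10R)-10-bromo-3,7,11,11-tetramethyl-7-(triethylsilyloxy)spiro[5.5]undec-2-en-5-yl acetate F1. Addition of BrCl without direction (NBS, Et4NCl, CH2Cl2, −40 °C) is expected to place Br+ on the ring face anti to the pseudo-axial C7 and to open the bromonium ion at the tertiary carbon C3 from the opposite face, giving the (2S,3S,5R,6R,7R,10R)-2,10-dibromo-3-chloro-3,7,11,11-tetramethyl-7-(triethylsilyloxy)spiro[5.5]undecan-5-yl acetate F2. HF·pyridine then removes the silyl group and gives 15 directly.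

2. Step 4 (key cycloaddition). What may go wrong:
- the dienol ether may be consumed by protodesilylation or self-condensation faster than it adds to the fully substituted enone;
- the reaction may stop after the first C10–C11 bond, with bond rotation and no ring closure;
- the facial bias from the remote C3 methyl may be weak;
- the Lewis acid may ionise the allylic C10–Br bond.

Fallback (the cycloaddition made intramolecular and steered by a C5 carbinol; sets out from 6 and 4, returns at 7): reagent-controlled 1,2-reduction of 6 with (S)-2-methyl-CBS-oxazaborolidine and catecholborane should give (1R,5S)-5-methyl-2-(propan-2-ylidene)cyclohexan-1-ol F3, whose hydroxyl is pseudo-axial because of allylic strain. Treatment with iPr2Si(OTf)2/2,6-lutidine and then ketone 4/Et3N should link it to the dienol as the mixed silylene bis-ether F4. Heating (toluene, 180 °C, sealed tube) should bring about a type 1 intramolecular Diels–Alder reaction in which the six-membered tether delivers the diene to the face of C6=C11 that carries O5, giving the tricyclic 5,7-O-di(propan-2-yl)silylene cycloadduct F5 with C7 cis to O5 and the same C7/C10 relationship as in 7. HF·pyridine should free the (3S,5R,6R,7R,10R)-10-bromo-3,7,11,11-tetramethylspiro[5.5]undec-8-ene-5,7-diol F6. Dess–Martin periodinane should oxidise only the secondary C5 hydroxyl to the (3S,6S,7R,10R)-10-bromo-7-hydroxy-3,7,11,11-tetramethylspiro[5.5]undec-8-en-5-one F7, and TESOTf/2,6-lutidine should convert F7 into 7.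

3. Step 7 (deconjugation and C5 reduction). What may go wrong:
- deprotonation at the C3 methyl may lead to the exocyclic alkene isomer;
- protonation at C2 may return the conjugated enone, which is then reduced to the allylic alcohol;
- hydride may be delivered from the C7 face, giving the C5 epimer.

Fallback (an isolated dienyl ester in place of the kinetic protonation; sets out from 9, returns at 12): the thermodynamic linear dienol is trapped with Ac2O/TMSCl/NaI as the 5-acetoxy-2,4-diene (dienyl acetate of 9) F8, which can be freed of the exocyclic isomer. NaBH4 in EtOH/H2O at 0 °C should then release ketone 11 by ethanolysis of the enol ester in the presence of hydride and reduce it at once to 12. The buffered medium also allows the hydride source to be changed if the facial selectivity at C5 has to be corrected.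

**Further compounds**
F1 | step 8 | (5R,6R,7R,10R)-10-bromo-3,7,11,11-tetramethyl-7-(triethylsilyloxy)spiro[5.5]undec-2-en-5-yl acetate | CC(=O)O[C@@H]1CC(C)=CC[C@@]12C(C)(C)[C@H](Br)CC[C@@]2(C)O[Si](CC)(CC)CC
F2 | step 8 | (2S,3S,5R,6R,7R,10R)-2,10-dibromo-3-chloro-3,7,11,11-tetramethyl-7-(triethylsilyloxy)spiro[5.5]undecan-5-yl acetate | CC(=O)O[C@@H]1C[C@](C)(Cl)[C@@H](Br)C[C@@]12C(C)(C)[C@H](Br)CC[C@@]2(C)O[Si](CC)(CC)CC
F3 | step 4 | (1R,5S)-5-methyl-2-(propan-2-ylidene)cyclohexan-1-ol | O[C@@H]1C[C@@H](C)CCC1=C(C)C
F4 | step 4 | {[(2Z,4E)-5-bromopenta-2,4-dien-2-yl]oxy}{[(1R,5S)-5-methyl-2-(propan-2-ylidene)cyclohexyl]oxy}di(propan-2-yl)silane | C/C(O[Si](C(C)C)(C(C)C)O[C@@H]1C[C@@H](C)CCC1=C(C)C)=C/C=C/Br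
F5 | step 4 | (3S,5R,6R,7R,10R)-10-bromo-3,7,11,11-tetramethylspiro[5.5]undec-8-ene-5,7-diol 5,7-O-di(propan-2-yl)silylene derivative | CC(C)[Si]1(C(C)C)O[C@@H]2C[C@@H](C)CC[C@@]23C(C)(C)[C@H](Br)C=C[C@@]3(C)O1
F6 | step 4 | (3S,5R,6R,7R,10R)-10-bromo-3,7,11,11-tetramethylspiro[5.5]undec-8-ene-5,7-diol | O[C@@H]1C[C@@H](C)CC[C@@]12C(C)(C)[C@H](Br)C=C[C@@]2(C)O
F7 | step 4 | (3S,6S,7R,10R)-10-bromo-7-hydroxy-3,7,11,11-tetramethylspiro[5.5]undec-8-en-5-one | O=C1C[C@@H](C)CC[C@@]12C(C)(C)[C@H](Br)C=C[C@@]2(C)O
F8 | step 7 | (7R,10R)-10-bromo-3,7,11,11-tetramethyl-7-(triethylsilyloxy)spiro[5.5]undeca-2,4-dien-5-yl acetate (C6 as in 9) | CC(=O)OC1=CC(C)=CC[C@@]12C(C)(C)[C@H](Br)CC[C@@]2(C)O[Si](CC)(CC)CC
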